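## The problem

The target 23 is a single cyclohexene. Nothing is fused or bridged, so the task is the placement of seven oxygens and four stereocentres on six ring carbons and one exocyclic carbon. The ring is numbered C1 (quaternary carbinol carrying C7H2OBz), C2 (allylic CH–OBz), C3=C4, C5 (allylic CH–OBz) and C6 (CH–OH). The configuration is (1R,2R,5R,6S): C1–O is cis to C5–O and trans to both C2–O and C6–O. C5 and C6 are ordinary secondary carbinols of the kind a hexose supplies. The tertiary carbinol C1 cannot be corrected once made and C2 sits beside it, so these two are best set together, by transfer from a centre already present and not by a face-selective addition. Three benzoates, two of them allylic, lie next to two free hydroxyls; base would move or remove them and hydrogenolysis would reduce the alkene, so the acyl groups must go on late and the last deprotection must be non-basic. The enabling feature is that C7 is a carboxyl-level carbon on the oxygenated C1 and that the C1–C2 bond flanks C3=C4. This is the retron of an α-alkoxy ester enolate Claisen rearrangement, and undoing it returns an oxygen to C4 and gives a δ-lactone (C7, C1, C6, C5, C4, ring O) whose carbinol carbon C4 carries an (E)-alkoxyvinyl group (C3=C2): a D-gluco hexuronic acid lactonised onto O2.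

## Retrosynthesis

**23 ⇒ 22.** The two O–Si bonds at C1 and C6 are cut last. Unmasking these hydroxyls any earlier would leave them beside benzoates during acylations. The forward step must remove a tertiary and a secondary silyl ether without ever forming an alkoxide.

**22 ⇒ 21 ⇒ 20 ⇒ 18 (with 19).** The three ester C–O bonds are cut in two rounds. The C2 and C5 oxygens are carried as arylmethyl ethers (4-methoxybenzyl, PMB, at C2; 2-naphthylmethyl, NAP, at C5) that one oxidative cleavage removes together, giving diol 21 from 20. C7 is benzoylated first (18 to 20), because a free primary hydroxyl 1,3 to the PMB ether would trap the oxocarbenium ion of the oxidative cleavage as a cyclic acetal. Diol 21 then takes up two further equivalents of 19, one on each allylic hydroxyl. Alcohol 18 carries no acyl group.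

**18 ⇒ 17.** C7 is taken back to the carboxylic acid, the oxidation level at which the key step delivers it.

**17 ⇒ 14 (key).** The C1–C2 bond is cut and the C4–O bond rejoined, turning the cyclohexenecarboxylic acid into δ-lactone 14.
- Against its neighbours: cutting C3=C4 (metathesis) or C4–C5 or C2–C3 (carbonyl additions) would leave the quaternary C1 to a reagent-controlled addition. Here C1 and C2 both arise by transfer in the ring-forming event.
- Simplification: 14 is a hexuronic acid lactone whose stereocentres come from the sugar pool. In sugar numbering the ring carbons map as C1 = sugar C5, C2 = added carbon C1′, C3 = sugar C1, C4 = sugar C2, C5 = sugar C3, C6 = sugar C4, C7 = sugar C6. Sugar C5 becomes sp2 on enolisation, so its configuration is immaterial.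
- Demands on the forward reaction: O-silylation of the lactone enolate must outrun β-elimination of the sugar C4 oxygen, the rearrangement must go through the bridged boat, and the enol ether must be purely E.
- Protecting groups: a cyclic acetal across O4/O5 would hold the C4–O bond near the enolate plane and so suppress elimination. The bridged transition state, however, needs that bond to swing roughly anti to the forming C–C bond. Two acyclic tert-butyldimethylsilyl (TBS) ethers are therefore kept, and elimination is met by in situ trapping.

**14 ⇒ 12 + 13.** The enol ether O–C(sp2) bond is cut. An alkoxymethylene olefination of an aldehyde would make the same compound in one step but as an E/Z mixture. A copper-mediated coupling of alkenylboronate 12 with alcohol 13 retains the alkene geometry, so that geometry is decided one step earlier. The coupling must be mild enough for the lactone.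

**12 ⇒ 10 + 11.** The C1=C1′ bond is cut to aldehyde 10 and the one-carbon boron reagent 11. The chromium-mediated olefination is E-selective, aldehyde-selective and non-basic, which an α-acyloxy, β-alkoxy aldehyde requires.

**10 ⇒ 9 ⇒ 8.** The aldehyde is masked as a diethyl dithioacetal and the silyl ethers are removed, leading back to lactone diol 8.

**8 ⇒ 6 (via 7).** The lactone C6–O2 bond and the two C–S bonds are cut, giving furanuronic acid 6. Opening the furanose releases O2 and O4. With O3 etherified, the acid can lactonise only onto O2 (O4 and O5 would give four- and three-membered rings), so the ring closure itself sorts the oxygens: O2 into the lactone, O4 and O5 left as the diol that is silylated.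

**6 ⇒ 4 ⇒ 3 ⇒ 1 + 2.** C6 is returned to the alcohol level (primary-selective oxidation forward) and the NAP ether to the free 3-OH of 1. Compound 1 is preferred as entry because O3 is its only free hydroxyl. An entry at the uronic acid level would bring C6 ready-made but with O3 locked in a γ-lactone, the one oxygen that must become a stable ether. NAP is used at O3 instead of PMB because it must survive the protic acid of the steps from 3 to 8 and still fall to the same oxidant as PMB.

## Roads not taken

**Alternative 1:** cut C4–C5.
- Forward key step: CrCl2 with catalytic NiCl2 would convert the (Z)-iodoalkene of the open-chain aldehyde A2 into an alkenylchromium species that adds to the C5 aldehyde, closing the ring to A1.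
- Merits: the coupling tolerates esters and a free tertiary hydroxyl, and the Z geometry is what the ring needs. A1 already carries the C2 and C7 benzoates, so only C5 benzoylation and desilylation remain. That endgame is clearly shorter than the five steps that follow 17 here.
- Weak points: C5 is created in the closure by addition to an α-silyloxy aldehyde, so its configuration rests on substrate bias and not on transfer. A2 is a β-hydroxy aldehyde with a quaternary β-carbon (retro-aldol), and it carries two benzoates beside a free tertiary hydroxyl through a Z-iodo-olefination. The quaternary C1 must be made earlier by a face-selective C-branching of a sugar ketone.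
- Comparison: both plans use stoichiometric CrCl2 once. Alternative 1 wins on endgame economy. The chosen plan sets C1 and C2 stereospecifically and keeps the acylation pattern out of every organometallic step.

**Alternative 2:** cut the C5–O and C6–O bonds and take all six ring carbons and C7 from an arene.
- Forward key step: whole cells expressing toluene dioxygenase would add O2 to ethyl benzoate A3 to give the cis-dihydrodiol A4. No ring is closed.
- Merits: one step gives an enantiopure carbocycle with all seven carbons and with C6 already in the target configuration. In step count this is probably the shortest road, and that is conceded.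
- Weak points: in A4 C5–O is cis to C6–O, while 23 needs them trans, so C5 must be inverted. A Mitsunobu reaction with benzoic acid could do this and install the ester at once, a fair point in its favour. The C1=C2 bond of the diene ester must then be oxidised alone, to a trans tertiary-alcohol/secondary-ester pair on the correct face, with C3=C4 untouched; that regio- and facial selectivity is reagent-controlled. A fermentation facility with the specific strain is needed.
- Comparison: the chosen plan is longer (14 steps). Against that it uses only bench reagents, needs no inversion, and takes every centre from glucose or relays it from a glucose centre.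

**Alternative 3:** cut C2–C3.
- Forward key step: Hg(OCOCF3)2 in aqueous acetone would hydroxymercurate the exocyclic enol ether of the 2-C-branched glycoside A5. The hemiketal opens and the α-mercurio ketone adds to the aldehyde, giving cyclohexanone A6.
- Merits: this carbocyclisation is among the best-precedented sugar-to-cyclohexane conversions, also on densely oxygenated substrates. Its precedent is better than that of the lactone contraction used here.
- Weak points: A6 has C3 saturated and C4 as a ketone. The natural elimination of this β-hydroxy ketone runs toward C2=C3 and would lose the C2 oxygen. Reaching C3=C4 needs protection of C2–OH, regioselective enol triflate formation toward C3 and not C5, and reduction: three to four extra operations. The C2 configuration comes from an aldol of substrate-dependent selectivity. The quaternary branch of A5 again needs a face-selective addition to a ketone, and a mercury salt is used.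
- Comparison: the chosen plan delivers the alkene, C1 and C2 in the ring-forming event itself, at the price of a less tested key step.

Key step: step 9

Remark: the lactone series is numbered as D-glucuronic acid (C1–C6, with C1′ the added enol ether carbon) and the carbocycles as 23 (C1–C7). Diacetone-D-glucose 1 is taken as the commercial entry to the D-glucuronic acid series.

Step 1
Reactants: 1 1,2:5,6-di-O-isopropylidene-α-D-glucofuranose (diacetone-D-glucose); 2 2-(bromomethyl)naphthalene
Product: 3 1,2:5,6-di-O-isopropylidene-3-O-(2-naphthylmethyl)-α-D-glucofuranose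
Conditions: NaH, DMF, 0 °C → rt
Reagents that add atoms: none
Why: Williamson etherification of the only free hydroxyl; the NAP ether should withstand the protic acid of steps 2 and 4 much as a benzyl ether does, yet fall to DDQ together with the PMB ether in step 12.

Step 2
Reactants: 3 1,2:5,6-di-O-isopropylidene-3-O-(2-naphthylmethyl)-α-D-glucofuranose
Product: 4 1,2-O-isopropylidene-3-O-(2-naphthylmethyl)-α-D-glucofuranose
Conditions: AcOH/H2O (7:3), 40 °C
Reagents that add atoms: none
Why: Selective acid hydrolysis of the terminal dioxolane, which is far more labile than the ring-fused 1,2-acetal; a standard operation in this series.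

Step 3
Reactants: 4 1,2-O-isopropylidene-3-O-(2-naphthylmethyl)-α-D-glucofuranose
Product: 6 1,2-O-isopropylidene-3-O-(2-naphthylmethyl)-α-D-glucofuranuronic acid, via C6 aldehyde 5 (not isolated)
Conditions: TEMPO (cat.), PhI(OAc)2, MeCN/H2O (1:1), 0 °C → rt
Reagents that add atoms: water, O
Why: Oxoammonium (TEMPO/PhI(OAc)2) oxidation is selective for the primary alcohol; in water the aldehyde hydrate is oxidised on to the acid while the secondary 5-OH should remain.

Step 4
Reactants: 6 1,2-O-isopropylidene-3-O-(2-naphthylmethyl)-α-D-glucofuranuronic acid
Product: 8 3-O-(2-naphthylmethyl)-D-glucurono-6,2-lactone diethyl dithioacetal (δ-lactone; free 4-OH and 5-OH), via open-chain hydroxy acid 7 (not isolated)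
Conditions: EtSH, conc. HCl, 0 °C; then TsOH (cat.), PhMe, 40 °C, reduced pressure
Reagents that add atoms: ethanethiol, CCS
Why: Fischer-type transthioacetalisation opens the furanose acetal to the acyclic diethyl dithioacetal; the freed δ-hydroxy acid then lactonises under acid onto O2, the only hydroxyl that gives an unstrained ring.

Step 5
Reactants: 8 3-O-(2-naphthylmethyl)-D-glucurono-6,2-lactone diethyl dithioacetal
Product: 9 4,5-bis-O-(tert-butyldimethylsilyl)-3-O-(2-naphthylmethyl)-D-glucurono-6,2-lactone diethyl dithioacetal
Conditions: TBSOTf, 2,6-lutidine, CH2Cl2, −40 → 0 °C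
Reagents that add atoms: tert-butyldimethylsilyl trifluoromethanesulfonate, CC(C)(C)[Si](C)(C)OS(=O)(=O)C(F)(F)F
Why: Silyl triflate silylation of the two remaining cis hydroxyls under weakly basic conditions that neither open nor enolise the lactone; acyclic silyl ethers leave the C4–O bond free to turn anti to the forming bond in step 9.

Step 6
Reactants: 9 4,5-bis-O-(tert-butyldimethylsilyl)-3-O-(2-naphthylmethyl)-D-glucurono-6,2-lactone diethyl dithioacetal
Product: 10 4,5-bis-O-(tert-butyldimethylsilyl)-3-O-(2-naphthylmethyl)-aldehydo-D-glucurono-6,2-lactone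
Conditions: HgCl2, CaCO3, MeCN/H2O (4:1), rt
Reagents that add atoms: water, O
Why: Thiophilic-metal-assisted dithioacetal hydrolysis, the classical route to 2-O-acyl aldehydo sugars; the CaCO3 buffer keeps the medium neutral so that the aldehyde should neither epimerise at C2 (the centre that later controls C1) nor lose the C3 ether by β-elimination.

Step 7
Reactants: 10 4,5-bis-O-(tert-butyldimethylsilyl)-3-O-(2-naphthylmethyl)-aldehydo-D-glucurono-6,2-lactone; 11 2-(dichloromethyl)-4,4,5,5-tetramethyl-1,3,2-dioxaborolane
Product: 12 (E)-alkenylboronate: the lactone of 10 with C1HO replaced by (E)-C1H=C1′H–B(pinacolato)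
Conditions: CrCl2, LiI, THF, 0 °C → rt
Reagents that add atoms: none
Why: Takai–Utimoto borylolefination: a geminal dichromium species from the dihalomethylboronate adds to the aldehyde and eliminates to the (E)-alkenylboronate; the reagent is non-basic and aldehyde-selective, so lactone, silyl ethers and the C2 centre should be untouched.

Step 8
Reactants: 12 (E)-alkenylboronate lactone; 13 4-methoxybenzyl alcohol
Product: 14 4,5-bis-O-(tert-butyldimethylsilyl)-3-O-(2-naphthylmethyl)-D-glucurono-6,2-lactone with C1HO replaced by (E)-C1H=C1′H–O-(4-methoxybenzyl)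
Conditions: Cu(OAc)2, Et3N, 13 (excess, as solvent), 4 Å MS, air, rt
Reagents that add atoms: none
Why: Chan–Lam–Evans-type oxidative C–O coupling of an alkenylboronate with an aliphatic alcohol; transmetallation to copper and C–O reductive elimination retain the alkene geometry, so the (E)-enol ether follows from the E boronate.

Step 9
Reactants: 14 (E)-enol ether δ-lactone
Product: 17 1,6-bis(tert-butyldimethylsilyloxy)-2-(4-methoxybenzyloxy)-5-(2-naphthylmethoxy)cyclohex-3-ene-1-carboxylic acid (C1–O cis to C5–O and trans to C2–O and C6–O; absolute configuration as in 23), via silyl ketene acetal 15 (not isolated), via trimethylsilyl ester 16 (not isolated)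
Conditions: Me3SiCl/Et3N, KN(SiMe3)2, THF/PhMe, −78 °C; then PhMe, 80 °C; then aq. NaH2PO4, rt
Reagents that add atoms: chlorotrimethylsilane, C[Si](C)(C)Cl (retained in 15 and 16 only)
Why: KN(SiMe3)2 removes H5 (sugar numbering) of 14 with Me3SiCl already present, so the potassium enolate is silylated on oxygen to cyclic ketene acetal 15 before it can expel the C4 silyloxy group; on warming, 15 undergoes a concerted suprafacial [3,3] shift in which the ketene acetal carbon bonds to the alkoxy-bearing terminus of the enol ether while the allylic lactone C–O bond breaks, giving silyl ester 16 and, after hydrolysis, acid 17. The closest known reaction type is the Ireland–Claisen ring contraction of alkenyl lactones to cycloalkenecarboxylic acids, here in its α-alkoxy form with an enol ether as the allyl partner. The cyclohexene closes by the sigmatropic shift itself: the two-carbon tether between the reacting termini allows only a boat-like, bicyclo[2.2.2]-type transition state in which the new bond forms on the lactone face that carries the alkenyl group. C1 (ring numbering) is therefore fixed by the sugar C2 carbinol centre, which is spent as it becomes the sp2 carbon C4; the new C1–C2 bond is cis to the departing oxygen, which places C1–O cis to C5–O and trans to C6–O. C2 is fixed by the E geometry of the enol ether, whose alkoxy group lies on the side of the boat away from the tether and so ends trans to C1–O. The step needs O-silylation to outrun β-elimination, which the in situ silyl chloride and the low temperature should secure. It also needs the conformer with the C4–OTBS bond anti to the forming bond, which the acyclic silyl ethers leave accessible.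

Step 10
Reactants: 17 cyclohexenecarboxylic acid
Product: 18 [1,6-bis(tert-butyldimethylsilyloxy)-2-(4-methoxybenzyloxy)-5-(2-naphthylmethoxy)cyclohex-3-en-1-yl]methanol (configuration as in 23)
Conditions: LiAlH4, THF, 0 → 50 °C; aq. potassium sodium tartrate
Reagents that add atoms: none
Why: Hydride reduction of the carboxylic acid to the primary alcohol; ethers, silyl ethers and the isolated alkene are inert, and the neutral tartrate work-up avoids base-induced silyl migration from the tertiary oxygen to the new primary one.

Step 11
Reactants: 18 primary alcohol; 19 benzoyl chloride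
Product: 20 [1,6-bis(tert-butyldimethylsilyloxy)-2-(4-methoxybenzyloxy)-5-(2-naphthylmethoxy)cyclohex-3-en-1-yl]methyl benzoate (configuration as in 23)
Conditions: pyridine, DMAP (cat.), CH2Cl2, 0 °C → rt
Reagents that add atoms: none
Why: DMAP-catalysed acylation of the only free hydroxyl; done before the oxidative ether cleavage so that no hydroxyl sits 1,3 to the PMB ether, where it would capture the oxocarbenium ion as a cyclic acetal.

Step 12
Reactants: 20 C7 benzoate
Product: 21 [1,6-bis(tert-butyldimethylsilyloxy)-2,5-dihydroxycyclohex-3-en-1-yl]methyl benzoate (configuration as in 23)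
Conditions: DDQ, CH2Cl2/aq. NaH2PO4–Na2HPO4 (pH 7), 0 °C → rt
Reagents that add atoms: none
Why: Oxidative cleavage of both arylmethyl ethers by hydride abstraction and hydrolysis of the oxocarbenium ions (PMB first, NAP more slowly); benzoate, silyl ethers and the alkene are not expected to react, and the buffer protects the silyl ethers.

Step 13
Reactants: 21 2,5-diol; 19 benzoyl chloride
Product: 22 [2,5-bis(benzoyloxy)-1,6-bis(tert-butyldimethylsilyloxy)cyclohex-3-en-1-yl]methyl benzoate (configuration as in 23)
Conditions: 19 (2.5 equiv in all), pyridine, DMAP, CH2Cl2, rt → 40 °C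
Reagents that add atoms: benzoyl chloride, O=C(Cl)c1ccccc1 (a second equivalent of 19, for the second hydroxyl)
Why: DMAP-catalysed benzoylation of the two allylic secondary hydroxyls, each of which takes up one equivalent of 19; C1–O and C6–O are silylated, so the acylation pattern of the target results without selection between hydroxyls.

Step 14
Reactants: 22 tribenzoate bis-silyl ether
Product: 23 [(1R,2R,5R,6S)-2,5-bis(benzoyloxy)-1,6-dihydroxycyclohex-3-en-1-yl]methyl benzoate
Conditions: HF·pyridine, THF/pyridine, 0 → 40 °C
Reagents that add atoms: none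
Why: Acidic fluoride cleaves the secondary and then the tertiary silyl ether without forming an alkoxide, so the neighbouring benzoates should neither migrate nor hydrolyse.

## Compound list

1 | 1,2:5,6-di-O-isopropylidene-α-D-glucofuranose (diacetone-D-glucose) | CC1(C)OC[C@@H](O1)[C@H]1O[C@@H]2OC(C)(C)O[C@@H]2[C@H]1O | starting material
2 | 2-(bromomethyl)naphthalene | BrCc1ccc2ccccc2c1 | starting material
3 | 1,2:5,6-di-O-isopropylidene-3-O-(2-naphthylmethyl)-α-D-glucofuranose | CC1(C)OC[C@@H](O1)[C@H]1O[C@@H]2OC(C)(C)O[C@@H]2[C@H]1OCc1ccc2ccccc2c1 | intermediate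
4 | 1,2-O-isopropylidene-3-O-(2-naphthylmethyl)-α-D-glucofuranose | OC[C@@H](O)[C@H]1O[C@@H]2OC(C)(C)O[C@@H]2[C@H]1OCc1ccc2ccccc2c1 | intermediate
5 | 1,2-O-isopropylidene-3-O-(2-naphthylmethyl)-α-D-gluco-hexodialdo-1,4-furanose (C6 aldehyde, formed in situ) | O=C[C@@H](O)[C@H]1O[C@@H]2OC(C)(C)O[C@@H]2[C@H]1OCc1ccc2ccccc2c1 | intermediate
6 | 1,2-O-isopropylidene-3-O-(2-naphthylmethyl)-α-D-glucofuranuronic acid | OC(=O)[C@@H](O)[C@H]1O[C@@H]2OC(C)(C)O[C@@H]2[C@H]1OCc1ccc2ccccc2c1 | intermediate
7 | 3-O-(2-naphthylmethyl)-D-glucuronic acid diethyl dithioacetal (open chain, formed in situ) | OC(=O)[C@@H](O)[C@@H](O)[C@H](OCc1ccc2ccccc2c1)[C@@H](O)C(SCC)SCC | intermediate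
8 | 3-O-(2-naphthylmethyl)-D-glucurono-6,2-lactone diethyl dithioacetal | O=C1O[C@@H](C(SCC)SCC)[C@@H](OCc2ccc3ccccc3c2)[C@H](O)[C@@H]1O | intermediate
9 | 4,5-bis-O-(tert-butyldimethylsilyl)-3-O-(2-naphthylmethyl)-D-glucurono-6,2-lactone diethyl dithioacetal | O=C1O[C@@H](C(SCC)SCC)[C@@H](OCc2ccc3ccccc3c2)[C@H](O[Si](C)(C)C(C)(C)C)[C@@H]1O[Si](C)(C)C(C)(C)C | intermediate
10 | 4,5-bis-O-(tert-butyldimethylsilyl)-3-O-(2-naphthylmethyl)-aldehydo-D-glucurono-6,2-lactone | O=C1O[C@@H](C=O)[C@@H](OCc2ccc3ccccc3c2)[C@H](O[Si](C)(C)C(C)(C)C)[C@@H]1O[Si](C)(C)C(C)(C)C | intermediate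
11 | 2-(dichloromethyl)-4,4,5,5-tetramethyl-1,3,2-dioxaborolane | CC1(C)OB(C(Cl)Cl)OC1(C)C | starting material
12 | (E)-alkenylboronate: lactone of 10 with C1HO replaced by (E)-CH=CH–B(pinacolato) | O=C1O[C@@H](/C=C/B2OC(C)(C)C(C)(C)O2)[C@@H](OCc2ccc3ccccc3c2)[C@H](O[Si](C)(C)C(C)(C)C)[C@@H]1O[Si](C)(C)C(C)(C)C | intermediate
13 | 4-methoxybenzyl alcohol | COc1ccc(CO)cc1 | starting material
14 | (E)-enol ether lactone: lactone of 10 with C1HO replaced by (E)-CH=CH–O-(4-methoxybenzyl) | O=C1O[C@@H](/C=C/OCc2ccc(OC)cc2)[C@@H](OCc2ccc3ccccc3c2)[C@H](O[Si](C)(C)C(C)(C)C)[C@@H]1O[Si](C)(C)C(C)(C)C | intermediate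
15 | cyclic trimethylsilyl ketene acetal of 14 (formed in situ) | C[Si](C)(C)OC1=C(O[Si](C)(C)C(C)(C)C)[C@@H](O[Si](C)(C)C(C)(C)C)[C@H](OCc2ccc3ccccc3c2)[C@H](/C=C/OCc2ccc(OC)cc2)O1 | intermediate
16 | trimethylsilyl ester of 17 (formed in situ) | C[Si](C)(C)OC(=O)[C@]1(O[Si](C)(C)C(C)(C)C)[C@H](OCc2ccc(OC)cc2)C=C[C@@H](OCc2ccc3ccccc3c2)[C@@H]1O[Si](C)(C)C(C)(C)C | intermediate
17 | 1,6-bis(tert-butyldimethylsilyloxy)-2-(4-methoxybenzyloxy)-5-(2-naphthylmethoxy)cyclohex-3-ene-1-carboxylic acid, configuration as in 23 | OC(=O)[C@]1(O[Si](C)(C)C(C)(C)C)[C@H](OCc2ccc(OC)cc2)C=C[C@@H](OCc2ccc3ccccc3c2)[C@@H]1O[Si](C)(C)C(C)(C)C | intermediate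
18 | [1,6-bis(tert-butyldimethylsilyloxy)-2-(4-methoxybenzyloxy)-5-(2-naphthylmethoxy)cyclohex-3-en-1-yl]methanol, configuration as in 23 | OC[C@]1(O[Si](C)(C)C(C)(C)C)[C@H](OCc2ccc(OC)cc2)C=C[C@@H](OCc2ccc3ccccc3c2)[C@@H]1O[Si](C)(C)C(C)(C)C | intermediate
19 | benzoyl chloride | O=C(Cl)c1ccccc1 | starting material
20 | C7 benzoate of 18 | O=C(OC[C@]1(O[Si](C)(C)C(C)(C)C)[C@H](OCc2ccc(OC)cc2)C=C[C@@H](OCc2ccc3ccccc3c2)[C@@H]1O[Si](C)(C)C(C)(C)C)c1ccccc1 | intermediate
21 | [1,6-bis(tert-butyldimethylsilyloxy)-2,5-dihydroxycyclohex-3-en-1-yl]methyl benzoate, configuration as in 23 | O=C(OC[C@]1(O[Si](C)(C)C(C)(C)C)[C@H](O)C=C[C@@H](O)[C@@H]1O[Si](C)(C)C(C)(C)C)c1ccccc1 | intermediate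
22 | [2,5-bis(benzoyloxy)-1,6-bis(tert-butyldimethylsilyloxy)cyclohex-3-en-1-yl]methyl benzoate, configuration as in 23 | O=C(OC[C@]1(O[Si](C)(C)C(C)(C)C)[C@H](OC(=O)c2ccccc2)C=C[C@@H](OC(=O)c2ccccc2)[C@@H]1O[Si](C)(C)C(C)(C)C)c1ccccc1 | intermediate
23 | [(1R,2R,5R,6S)-2,5-bis(benzoyloxy)-1,6-dihydroxycyclohex-3-en-1-yl]methyl benzoate | O=C(OC[C@]1(O)[C@H](OC(=O)c2ccccc2)C=C[C@@H](OC(=O)c2ccccc2)[C@@H]1O)c1ccccc1 | target

## Step count and least certain steps

Total: 14 steps. Longest linear sequence: 14 steps (from 1; compounds 2, 11, 13 and 19 are commercial).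

**Step 9 (key step).**
- What may go wrong: β-elimination of the C4 silyloxy group from the potassium enolate before O-silylation, because the δ-lactone can place that C–O bond parallel to the enolate π-system. The labile trimethylsilyl ketene acetal may also decay (hydrolysis, silyl transfer to carbon) during the heating that the congested boat may require; in that boat C1–O and C2–O are eclipsed across the forming bond.
- Fallback (sets out from 14, returns at 17): the sigmatropic substrate would be made without any metal enolate. tert-Butyldimethylsilyl triflate and Et3N silylate the lactone carbonyl oxygen, and the amine then removes H5 from the oxocarbenium ion, so a carbanion beside the C4 silyloxy group never exists. This gives the tert-butyldimethylsilyl ketene acetal F1, which is robust enough to be freed from ammonium salts. It is rearranged in a separate thermal operation (PhMe, 80–110 °C) to the silyl ester F2, and K2CO3 in aqueous methanol then frees 17.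

**Step 8.**
- What may go wrong: opening of the lactone by the alcohol, which is present in large excess together with an amine; or protodeboronation and slow transmetallation of the hindered boronate.
- Fallback (sets out from 10, returns at 14): the enol ether would be made by C=C instead of C–O bond formation. Wittig reaction of 10 with the ylide from (4-methoxybenzyloxymethyl)triphenylphosphonium chloride and NaN(SiMe3)2 (THF, −78 °C) gives 14 together with its (Z)-isomer F3, which is removed by chromatography. Steps 7 and 8 are bypassed at the price of geometric control.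

**Step 4.**
- What may go wrong: partial loss of the NAP ether under thiol and strong acid, competing closure to 1-thioglycosides, or incomplete lactonisation.
- Fallback (sets out from 6, returns at 12): no thiol and no strong anhydrous acid are used. Aqueous CF3CO2H removes the acetonide of 6 to give 3-O-(2-naphthylmethyl)-D-glucuronic acid F4 as a hemiacetal mixture. Excess Ph3P=CH2 methylenates its aldehyde form to the open-chain C1-methylene hydroxy acid F5. Acid-catalysed lactonisation gives the vinyl δ-lactone diol F6, and TBSOTf gives its bis-silyl ether F7. Cross-metathesis of F7 with 4,4,5,5-tetramethyl-2-vinyl-1,3,2-dioxaborolane (second-generation Hoveyda–Grubbs catalyst) then gives 12, replacing steps 4 to 7 and aldehyde 10.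

**Step 14.**
- What may go wrong: incomplete cleavage of the tertiary silyl ether, which is hindered and flanked by three oxygenated carbons, and benzoyl migration if the exposure has to be long.
- Fallback (sets out from 18, returns at 23): the silyl groups would be exchanged while no ester is present. Tetrabutylammonium fluoride (THF, with heating if needed) strips both silyl ethers of 18 to triol F8. One equivalent of 19 (pyridine, −20 °C) acylates the primary hydroxyl to benzoate F9. Et3SiOTf/2,6-lutidine covers the secondary and tertiary hydroxyls as the bis(triethylsilyl) ether F10. DDQ gives diol F11 and two equivalents of 19 give the tribenzoate F12, whose triethylsilyl ethers should fall readily to HF·pyridine to give 23. This route is one step longer.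

## Further compounds

F1 | step 9 | cyclic tert-butyldimethylsilyl ketene acetal of 14 | CC(C)(C)[Si](C)(C)OC1=C(O[Si](C)(C)C(C)(C)C)[C@@H](O[Si](C)(C)C(C)(C)C)[C@H](OCc2ccc3ccccc3c2)[C@H](/C=C/OCc2ccc(OC)cc2)O1
F2 | step 9 | tert-butyldimethylsilyl ester of 17 | CC(C)(C)[Si](C)(C)OC(=O)[C@]1(O[Si](C)(C)C(C)(C)C)[C@H](OCc2ccc(OC)cc2)C=C[C@@H](OCc2ccc3ccccc3c2)[C@@H]1O[Si](C)(C)C(C)(C)C
F3 | step 8 | (Z)-isomer of 14 | O=C1O[C@@H](/C=C\OCc2ccc(OC)cc2)[C@@H](OCc2ccc3ccccc3c2)[C@H](O[Si](C)(C)C(C)(C)C)[C@@H]1O[Si](C)(C)C(C)(C)C
F4 | step 4 | 3-O-(2-naphthylmethyl)-D-glucuronic acid (drawn open-chain) | O=C[C@H](O)[C@@H](OCc1ccc2ccccc2c1)[C@H](O)[C@H](O)C(=O)O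
F5 | step 4 | open-chain C1-methylene analogue of F4 (hept-6-enonic acid, D-gluco-derived configuration) | C=C[C@H](O)[C@@H](OCc1ccc2ccccc2c1)[C@H](O)[C@H](O)C(=O)O
F6 | step 4 | vinyl δ-lactone diol (6,2-lactone of F5) | O=C1O[C@@H](C=C)[C@@H](OCc2ccc3ccccc3c2)[C@H](O)[C@@H]1O
F7 | step 4 | 4,5-bis-O-(tert-butyldimethylsilyl) ether of F6 | O=C1O[C@@H](C=C)[C@@H](OCc2ccc3ccccc3c2)[C@H](O[Si](C)(C)C(C)(C)C)[C@@H]1O[Si](C)(C)C(C)(C)C
F8 | step 14 | 1-(hydroxymethyl)-2-(4-methoxybenzyloxy)-5-(2-naphthylmethoxy)cyclohex-3-ene-1,6-diol, configuration as in 23 | OC[C@]1(O)[C@H](OCc2ccc(OC)cc2)C=C[C@@H](OCc2ccc3ccccc3c2)[C@@H]1O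
F9 | step 14 | C7 benzoate of F8 | O=C(OC[C@]1(O)[C@H](OCc2ccc(OC)cc2)C=C[C@@H](OCc2ccc3ccccc3c2)[C@@H]1O)c1ccccc1
F10 | step 14 | 1,6-bis-O-(triethylsilyl) ether of F9 | O=C(OC[C@]1(O[Si](CC)(CC)CC)[C@H](OCc2ccc(OC)cc2)C=C[C@@H](OCc2ccc3ccccc3c2)[C@@H]1O[Si](CC)(CC)CC)c1ccccc1
F11 | step 14 | [2,5-dihydroxy-1,6-bis(triethylsilyloxy)cyclohex-3-en-1-yl]methyl benzoate, configuration as in 23 | O=C(OC[C@]1(O[Si](CC)(CC)CC)[C@H](O)C=C[C@@H](O)[C@@H]1O[Si](CC)(CC)CC)c1ccccc1
F12 | step 14 | [2,5-bis(benzoyloxy)-1,6-bis(triethylsilyloxy)cyclohex-3-en-1-yl]methyl benzoate, configuration as in 23 | O=C(OC[C@]1(O[Si](CC)(CC)CC)[C@H](OC(=O)c2ccccc2)C=C[C@@H](OC(=O)c2ccccc2)[C@@H]1O[Si](CC)(CC)CC)c1ccccc1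
A1 | alternative 1 | [2-benzoyloxy-6-(tert-butyldimethylsilyloxy)-1,5-dihydroxycyclohex-3-en-1-yl]methyl benzoate, configuration as in 23 | O=C(OC[C@]1(O)[C@H](OC(=O)c2ccccc2)C=C[C@@H](O)[C@@H]1O[Si](C)(C)C(C)(C)C)c1ccccc1
A2 | alternative 1 | (Z)-4-benzoyloxy-3-(benzoyloxymethyl)-2-(tert-butyldimethylsilyloxy)-3-hydroxy-6-iodohex-5-enal, configured as A1 | O=C[C@H](O[Si](C)(C)C(C)(C)C)[C@](O)(COC(=O)c1ccccc1)[C@H](OC(=O)c1ccccc1)/C=C\I
A3 | alternative 2 | ethyl benzoate | CCOC(=O)c1ccccc1
A4 | alternative 2 | ethyl (5S,6R)-5,6-dihydroxycyclohexa-1,3-diene-1-carboxylate | CCOC(=O)C1=CC=C[C@H](O)[C@@H]1O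
A5 | alternative 3 | methyl 4-O-benzoyl-3-O-(tert-butyldimethylsilyl)-6-deoxy-2-C-(hydroxymethyl)-2,2′-O-isopropylidene-hex-5-enopyranoside, configured as A6 (one anomer drawn; the anomeric centre is lost in the key step) | CO[C@H]1OC(=C)[C@@H](OC(=O)c2ccccc2)[C@H](O[Si](C)(C)C(C)(C)C)[C@]12COC(C)(C)O2
A6 | alternative 3 | 4-oxocyclohexane with C2–OH, C1/C7 O-isopropylidene, C6 tert-butyldimethylsilyl ether and C5 benzoate (ring numbering of 23) | CC1(C)OC[C@]2(O1)[C@H](O)CC(=O)[C@@H](OC(=O)c1ccccc1)[C@@H]2O[Si](C)(C)C(C)(C)C
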